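If X.E is the product wanted, the question is how much X meets E before L has built up in the flask.

X 2.0 mM; L 2.40 mM (fed, over 3.0 min); E 2.40 mM; time 1.0 h; the fed solution adds 0.50 times the starting volume

    X + L → X.L (k1 = 4.04 M⁻¹ s⁻¹)
    X + E → X.E (k2 = 2.90 M⁻¹ s⁻¹)
    X.L → D (k3 = 0.0149 s⁻¹)

- charges are per starting volume, the dose included; the dosed solution carries all of it
- the reaction counts as stopped when no species that holds the X changes by six tenths of a point or more over the second half of the time
- run time (flask): 1.0 h

* which holds at 1.0 h: what has brought the reaction to rest, or that it has not come to rest (forward and back rates have come level / all of X has reacted / it is still moving / E has run out first / L has run out first)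
* how much of the X has reacted by 1.0 h
* how much X.E there is at 1.0 h, in percent of the X charged
* how much D there is at 1.0 h, in percent of the X charged

The end state comes first. The half-life of X is 1.7 min by the E step alone and 1.2 min by the L step alone with L's whole charge counted as present at once, both short against the 1.0 h. X.L drains with a half-life of 0.78 min. So X should end as X.E or D, and the asked amounts reduce to one split.

That split follows two pulls on X, each a rate constant times a reagent concentration that changes during the run. E stands in the flask from the start and at its charge pulls at 0.418 min⁻¹. L arrives steadily, so its pull starts from nothing and climbs.

The crossover time is the moment when L as fed, with none consumed and the added volume ignored, pulls as hard as E at its charge: the feed time multiplied by E's pull and divided by the pull of L's whole charge. Here it comes to 2.15 min, inside the feed. The rule is to hold the crossover time against the half-life of X under E. In this flask the half-life of 1.7 min is shorter, so on this estimate E pulls harder up to that time, and the reckoning commits to X.E ending ahead of D, without a finer figure.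

The forecast gives all of X has reacted, with conversion 100 %, X.E 57.5 % (range 54 % to 61 %) and D 42.5 % (range 39 % to 46 %), holding that “E takes the early lead because L is still being dosed in”.

The simulation gives all of X has reacted: conversion 100 %, X.E 57.2 % and D 42.8 %.

In this flask the crossover time of 2.15 min stood above the half-life of 1.7 min, and X.E finished ahead of D. The neighbouring flask takes 6.0 mM of L in place of 2.40 mM, with the other charges held. The crossover time of that flask, reckoned the same way, is 0.860 min, now below the same half-life, so the reckoning puts D ahead of X.E. That flask ends with X.E at 43.4 % and D at 56.6 %.

The rate constants are assumed; what happens was integrated by code.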